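**Retrosynthetic overview**
1. Feature: in ring A (C1 CMe2, C2 CHBr, C3 CHOH, C4 =CH, C5 C(Me)=, C6 spiro) the spiro carbon C6 lies between C5 and C1. With C5 written as a ketone and a formyl group placed on C6, C6 is the α-carbon of an enolised β-keto aldehyde and has no fixed configuration until its fourth carbon is attached.
2. Key disconnection: ring B (C6–C11) is cut at C6–C11 (Michael addition) and C7–C8 (aldol condensation). This leads to the formyl ketone and methyl vinyl ketone, and a chiral amine fixes C6.
3. Ring order: ring A comes ready-made from dimedone. Ring B is closed second as a cyclohexenone, whose C=O becomes C9(Me)Br, whose α-CH becomes C8HCl and whose formyl CH becomes C7H2.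
4. Carbon work after the annulation: the ring B enone becomes the C8=C9(Me) alkene (conjugate reduction, triflate, Negishi coupling). The vinylogous ester becomes the C5(Me)=C4–C3=O enone (methylcerium, then acid).
5. Heteroatoms last: C2–Br (α′-bromination), C8–Cl and C9–OH (epoxide, then chloride), C9–Br (substitution with chlorine participation), C3–OH (1,2-reduction).

Key step: step 3

Locants: all spiro compounds keep one numbering. C1 = CMe2, C2, C3, C4, C5 = ring A carbon next to the spiro centre, C6 = spiro, C7 = formyl-derived carbon, C8, C9, C10, C11.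
Assumption: the sense of induction of the cinchona catalyst on this donor cannot be derived beforehand. The quinidine-derived base is written here, and its quinine-derived pseudo-enantiomer replaces it if the spiro dienedione turns out to have the opposite configuration.
Assumption: ring B is taken to react in the half-chair or chair that keeps C1Me2 (pseudo)equatorial and the flat C5 flank (pseudo)axial. Steps 7 to 10 draw their stereochemical arguments from this picture.

Step 1
Reactants: 1 dimedone (5,5-dimethylcyclohexane-1,3-dione); 2 isobutanol (2-methylpropan-1-ol)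
Product: 3 3-isobutoxy-5,5-dimethylcyclohex-2-en-1-one
Conditions: p-TsOH·H2O (2 mol %), toluene, reflux, Dean–Stark trap
Reagents that add atoms: none
Why: Acid-catalysed condensation of the enolised 1,3-diketone with the alcohol (vinylogous Fischer esterification) is driven by azeotropic removal of water, the symmetry of 1 allows only one product, and no stereocentre arises.

Step 2
Reactants: 3 3-isobutoxy-5,5-dimethylcyclohex-2-en-1-one; 4 ethyl formate
Product: 6 6-formyl-3-isobutoxy-5,5-dimethylcyclohex-2-en-1-one (racemic; mostly enol), via lithium enolate 5 (not isolated)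
Conditions: LDA, THF, −78 °C; 4, −78 → 0 °C; 1 M HCl
Reagents that add atoms: none
Why: LDA deprotonates a 3-alkoxyenone kinetically at the α′ carbon (the regiochemistry of Stork–Danheiser alkylations), and crossed Claisen condensation of enolate 5 with the non-enolisable formate is pulled forward by the chelated lithium salt of the β-keto aldehyde; the new CH centre is stereolabile because 6 rests as its enol, so it is carried as the racemate.

Step 3
Reactants: 6 6-formyl-3-isobutoxy-5,5-dimethylcyclohex-2-en-1-one; 7 methyl vinyl ketone (but-3-en-2-one)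
Product: 10 (6S)-3-isobutoxy-1,1-dimethylspiro[5.5]undeca-3,7-diene-5,9-dione, via Michael adduct 8 (not isolated), via ketol 9 (not isolated)
Conditions: 9-O-(phenanthren-9-yl)cupreidine (C33H30N2O2, 10 mol %), 7 (3 equiv), CH2Cl2, −20 °C → rt; then pyrrolidine (30 mol %), AcOH (30 mol %), 4 Å sieves, 40 °C
Reagents that add atoms: none
Why: The quinuclidine nitrogen of the catalyst takes the proton of enolised 6 while its 6′-phenol hydrogen-bonds to the carbonyl of 7, so the ion-paired planar enolate adds through the formyl-bearing carbon to the vinyl ketone (C6–C11 bond) and gives 8; enamine formation at the new methyl ketone then brings about aldol addition to the formyl carbon (C8–C7 bond, ketol 9), and loss of water gives 10. The closest known reaction type is the cinchona-base-catalysed asymmetric Michael addition of α-substituted cyclic 1,3-dicarbonyl compounds to methyl vinyl ketone followed by aldol condensation, that is an asymmetric Robinson annulation, run here as a spiroannulation. Ring B closes in a 6-(enolendo)-exo-trig aldol. The only lasting stereocentre, spiro C6, is set under catalyst control in the Michael step: both enantiomers of keto-6 pass through the same achiral enol, and the catalyst has to tell apart the two flanks of the reacting carbon, the flat C5 carbonyl against C1Me2, which sit directly on it. The step needs C- rather than O-alkylation and reaction at C6 rather than at the γ-carbon C2, which the double activation of C6 secures, and it needs the aldol to go to the aldehyde and not to the C5 carbonyl, which the higher electrophilicity of CHO over a hindered vinylogous ester secures. The carbinol centre of 9 disappears on dehydration, and hydroxide and alkoxide are kept out so that retro-Claisen loss of the formyl group does not overtake ring closure.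

Step 4
Reactants: 10 (6S)-3-isobutoxy-1,1-dimethylspiro[5.5]undeca-3,7-diene-5,9-dione
Product: 12 (6S)-3-isobutoxy-1,1-dimethyl-5-oxospiro[5.5]undeca-3,8-dien-9-yl trifluoromethanesulfonate, via lithium enolate 11 (not isolated)
Conditions: Li[HB(s-Bu)3] (1.05 equiv), THF, −78 °C; PhNTf2, −78 → 0 °C; H2O
Reagents that add atoms: N-phenylbis(trifluoromethanesulfonimide), O=S(=O)(N(c1ccccc1)S(=O)(=O)C(F)(F)F)C(F)(F)F
Why: The bulky borohydride delivers hydride in the 1,4 sense to the ring B enone, whose β-carbon C7 bears only hydrogen, while the electron-rich and neopentyl vinylogous ester is left alone at −78 °C, and O-sulfonylation of the regiodefined enolate 11 before it can equilibrate locks the double bond between C8 and C9 (conjugate reduction with enolate trapping); C6 is untouched and no new stereocentre forms.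

Step 5
Reactants: 12 (6S)-3-isobutoxy-1,1-dimethyl-5-oxospiro[5.5]undeca-3,8-dien-9-yl trifluoromethanesulfonate
Product: 13 (6S)-3-isobutoxy-1,1,9-trimethylspiro[5.5]undeca-3,8-dien-5-one
Conditions: MeZnCl (1.5 equiv), Pd(PPh3)4 (5 mol %), THF, 0 °C → rt
Reagents that add atoms: methylzinc chloride, C[Zn]Cl
Why: In this Negishi coupling zerovalent palladium inserts into the C9–O bond of the enol triflate, methyl passes over from zinc and reductive elimination gives the trisubstituted alkene with the double bond where the triflate held it, and methylzinc chloride is too mild to add to the C5 carbonyl.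

Step 6
Reactants: 13 (6S)-3-isobutoxy-1,1,9-trimethylspiro[5.5]undeca-3,8-dien-5-one
Product: 15 (6S)-1,1,5,9-tetramethylspiro[5.5]undeca-4,8-dien-3-one, via tertiary carbinol 14 (not isolated)
Conditions: MeLi, CeCl3 (anhydrous), THF, −78 → 0 °C; then 1 M HCl, THF, rt
Reagents that add atoms: methyllithium, [Li]C; water, O
Why: In this Stork–Danheiser transposition the weakly basic, oxophilic methylcerium reagent adds 1,2 to the hindered C5 carbonyl, acid then ionises the tertiary allylic carbinol 14, water adds at C3 of the alkoxyallyl cation and isobutanol leaves, which gives the conjugated enone; the transient C5 carbinol centre is lost again and C6 is not involved.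

Step 7
Reactants: 15 (6S)-1,1,5,9-tetramethylspiro[5.5]undeca-4,8-dien-3-one
Product: 17 (2R,6R)-2-bromo-1,1,5,9-tetramethylspiro[5.5]undeca-4,8-dien-3-one, via silyl dienol ether 16 (not isolated)
Conditions: LDA, Me3SiCl, THF, −78 °C; volatiles removed; NBS, THF, −78 → 0 °C
Reagents that add atoms: N-bromosuccinimide, O=C1CCC(=O)N1Br; chlorotrimethylsilane, C[Si](C)(C)Cl (silicon stays only in 16)
Why: As with isophorone, LDA takes an α′ proton (C2–H) faster than a γ proton, in situ silylation gives the cross-conjugated dienol ether 16, and NBS attacks its electron-rich C2 terminus much faster than the isolated C8=C9 alkene (bromination of a silyl enol ether); with the C5 flank pseudo-axial on ring B its methyl tips toward sp2 C8 rather than toward the axial hydrogen on C10, this fixes the ring A half-chair with C11 pseudo-axial, and only the (2R) epimer holds bromine equatorial in it, the (2S) epimer being convertible into it through the enol.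

Step 8
Reactants: 17 (2R,6R)-2-bromo-1,1,5,9-tetramethylspiro[5.5]undeca-4,8-dien-3-one
Product: 18 (2R,6R,8R,9S)-2-bromo-8,9-epoxy-1,1,5,9-tetramethylspiro[5.5]undec-4-en-3-one
Conditions: mCPBA, CH2Cl2, 0 °C
Reagents that add atoms: 3-chloroperbenzoic acid, O=C(OO)c1cccc(Cl)c1
Why: Prilezhaev epoxidation picks the electron-rich trisubstituted C8=C9 alkene over the electron-poor bromoenone, and the peracid should come in on the ring B face turned away from the pseudo-axial C5 flank and its overhanging methyl, so that oxygen sits cis to C1 and C9 is set as (S).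

Step 9
Reactants: 18 (2R,6R,8R,9S)-2-bromo-8,9-epoxy-1,1,5,9-tetramethylspiro[5.5]undec-4-en-3-one
Product: 19 (2R,6R,8S,9S)-2-bromo-8-chloro-9-hydroxy-1,1,5,9-tetramethylspiro[5.5]undec-4-en-3-one
Conditions: LiCl (5 equiv), AcOH, THF, rt → 45 °C
Reagents that add atoms: lithium chloride, [Li+].[Cl-]
Why: Buffered lithium chloride opens the acid-activated epoxide by an SN2 path at the secondary carbon C8 with inversion, and in the chair that keeps C1Me2 equatorial this is also the trans-diaxial opening demanded by the Fürst–Plattner rule, so steric and stereoelectronic preference agree and give chlorine at C8 cis to C5 (8S) with the tertiary C9–O bond unchanged (9S).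

Step 10
Reactants: 19 (2R,6R,8S,9S)-2-bromo-8-chloro-9-hydroxy-1,1,5,9-tetramethylspiro[5.5]undec-4-en-3-one
Product: 20 (2R,6R,8S,9S)-2,9-dibromo-8-chloro-1,1,5,9-tetramethylspiro[5.5]undec-4-en-3-one
Conditions: Me3SiBr (1.5 equiv), CH2Cl2, −40 → 0 °C
Reagents that add atoms: bromotrimethylsilane, C[Si](C)(C)Br
Why: Bromotrimethylsilane turns tertiary alcohols into bromides by ionisation (SN1), and here the axial C8 chlorine lies antiperiplanar to the leaving oxygen, so an unsymmetrical chlorine-bridged cation should form (anchimeric assistance) and be opened by bromide at its tertiary end C9 from the face that the oxygen left, which means net retention (9S, Br trans to Cl); the secondary chloride, the neopentyl C2 bromide and the enone do not ionise under these conditions.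

Step 11
Reactants: 20 (2R,6R,8S,9S)-2,9-dibromo-8-chloro-1,1,5,9-tetramethylspiro[5.5]undec-4-en-3-one
Product: 21 (2R,3S,6R,8S,9S)-2,9-dibromo-8-chloro-1,1,5,9-tetramethylspiro[5.5]undec-4-en-3-ol
Conditions: i-Bu2AlH, CH2Cl2, −78 °C; H2O work-up
Reagents that add atoms: none
Why: i-Bu2AlH reduces enones in the 1,2 sense, and the axial methyl on C1 blocks the axial trajectory at C3, so hydride comes in from the equatorial side next to the axial C2–H and gives the pseudo-axial (3S) alcohol cis to the equatorial bromine, as in hydride reductions of 3,3-dimethylcyclohexanones; at −78 °C the three carbon–halogen bonds are not touched.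

**Compound list**
1 | dimedone (5,5-dimethylcyclohexane-1,3-dione) | CC1(C)CC(=O)CC(=O)C1 | starting material
2 | isobutanol (2-methylpropan-1-ol) | CC(C)CO | starting material
3 | 3-isobutoxy-5,5-dimethylcyclohex-2-en-1-one | CC(C)COC1=CC(=O)CC(C)(C)C1 | intermediate
4 | ethyl formate | CCOC=O | starting material
5 | lithium 5-isobutoxy-3,3-dimethylcyclohexa-1,5-dien-1-olate (α′-enolate of 3) | [Li+].[O-]C1=CC(C)(C)CC(OCC(C)C)=C1 | intermediate
6 | 6-formyl-3-isobutoxy-5,5-dimethylcyclohex-2-en-1-one (racemic; mostly enol) | O=CC1C(=O)C=C(OCC(C)C)CC1(C)C | intermediate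
7 | methyl vinyl ketone (but-3-en-2-one) | CC(=O)C=C | starting material
8 | (1R)-4-isobutoxy-6,6-dimethyl-2-oxo-1-(3-oxobutyl)cyclohex-3-ene-1-carbaldehyde | O=C1C=C(OCC(C)C)CC(C)(C)[C@@]1(C=O)CCC(C)=O | intermediate
9 | (6R)-7-hydroxy-3-isobutoxy-1,1-dimethylspiro[5.5]undec-3-ene-5,9-dione (C7 epimers) | O=C1C=C(OCC(C)C)CC(C)(C)[C@@]12CCC(=O)CC2O | intermediate
10 | (6S)-3-isobutoxy-1,1-dimethylspiro[5.5]undeca-3,7-diene-5,9-dione | O=C1C=C(OCC(C)C)CC(C)(C)[C@@]12CCC(=O)C=C2 | intermediate
11 | lithium (6S)-3-isobutoxy-1,1-dimethyl-5-oxospiro[5.5]undeca-3,8-dien-9-olate | O=C1C=C(OCC(C)C)CC(C)(C)[C@@]12CCC([O-])=CC2.[Li+] | intermediate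
12 | (6S)-3-isobutoxy-1,1-dimethyl-5-oxospiro[5.5]undeca-3,8-dien-9-yl trifluoromethanesulfonate | O=C1C=C(OCC(C)C)CC(C)(C)[C@@]12CCC(OS(=O)(=O)C(F)(F)F)=CC2 | intermediate
13 | (6S)-3-isobutoxy-1,1,9-trimethylspiro[5.5]undeca-3,8-dien-5-one | O=C1C=C(OCC(C)C)CC(C)(C)[C@@]12CCC(C)=CC2 | intermediate
14 | (6S)-3-isobutoxy-1,1,5,9-tetramethylspiro[5.5]undeca-3,8-dien-5-ol (C5 epimers) | CC1(O)C=C(OCC(C)C)CC(C)(C)[C@@]12CCC(C)=CC2 | intermediate
15 | (6S)-1,1,5,9-tetramethylspiro[5.5]undeca-4,8-dien-3-one | CC1=CC(=O)CC(C)(C)[C@@]12CCC(C)=CC2 | intermediate
16 | (6R)-1,1,5,9-tetramethyl-3-(trimethylsilyloxy)spiro[5.5]undeca-2,4,8-triene | CC1=CC(O[Si](C)(C)C)=CC(C)(C)[C@@]12CCC(C)=CC2 | intermediate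
17 | (2R,6R)-2-bromo-1,1,5,9-tetramethylspiro[5.5]undeca-4,8-dien-3-one | CC1=CC(=O)[C@H](Br)C(C)(C)[C@@]12CCC(C)=CC2 | intermediate
18 | (2R,6R,8R,9S)-2-bromo-8,9-epoxy-1,1,5,9-tetramethylspiro[5.5]undec-4-en-3-one | CC1=CC(=O)[C@H](Br)C(C)(C)[C@@]12CC[C@]3(C)O[C@@H]3C2 | intermediate
19 | (2R,6R,8S,9S)-2-bromo-8-chloro-9-hydroxy-1,1,5,9-tetramethylspiro[5.5]undec-4-en-3-one | CC1=CC(=O)[C@H](Br)C(C)(C)[C@@]12CC[C@](C)(O)[C@@H](Cl)C2 | intermediate
20 | (2R,6R,8S,9S)-2,9-dibromo-8-chloro-1,1,5,9-tetramethylspiro[5.5]undec-4-en-3-one | CC1=CC(=O)[C@H](Br)C(C)(C)[C@@]12CC[C@](C)(Br)[C@@H](Cl)C2 | intermediate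
21 | (2R,3S,6R,8S,9S)-2,9-dibromo-8-chloro-1,1,5,9-tetramethylspiro[5.5]undec-4-en-3-ol | CC1=C[C@H](O)[C@H](Br)C(C)(C)[C@@]12CC[C@](C)(Br)[C@@H](Cl)C2 | target

Total step count: 11. Longest linear sequence: 11 steps, from 1 to 21.

**Steps most likely to fail**

Step 3. The donor carbon is neopentyl and the product carries two adjacent quaternary carbons.
- The Michael addition may be slow.
- The catalyst may discriminate poorly between the two faces of the enolate.
- Retro-Claisen loss of the formyl group from 8 may overtake the aldol closure.

The fallback uses a covalent auxiliary in place of a catalyst and sets out from 6. Condensation with D-valine diethylamide (toluene, 4 Å sieves) gives the hydrogen-bonded valinamide enaminone F1. With Cu(OAc)2·H2O (5 mol %) in acetone at room temperature, the chelated copper aza-enolate of F1 adds to 7 from the face left open by the isopropyl group and gives the valinamide imine F2. Hydrolysis with 1 M HCl returns the auxiliary and delivers 8, where the route is rejoined (pyrrolidine–AcOH closure to 10). L-valine diethylamide serves if the other sense is needed.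

Step 10. Several things may go wrong here.
- Ionisation may proceed without chlorine bridging if ring B flips to the chair with equatorial chlorine, so that configuration at C9 is lost.
- Proton loss from the cation may outrun capture by bromide.
- Traces of HBr may epimerise C2 through the enol.

The fallback replaces substitution at the alcohol by addition to an alkene and sets out from 19. Deliberate dehydration with SOCl2–pyridine at 0 °C proceeds by anti elimination of the axial chlorosulfite toward C10 and gives the endocyclic allylic chloride F3. Dry HBr in CH2Cl2 at −78 °C then adds in the Markovnikov sense, with the proton going to C10 and bromide to C9 anti to the allylic chlorine. The route is rejoined at 20.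

Step 9. Chloride has to reach C8 along an axial line next to the C5 flank, which creates three risks.
- The opening may be slow.
- Opening at the tertiary carbon C9 or Meinwald rearrangement of the epoxide may take over.
- The outcome depends on the facial selectivity of step 8.

**Further compounds**
F1 | step 3 | (2R)-N,N-diethyl-2-({(Z)-[4-isobutoxy-6,6-dimethyl-2-oxocyclohex-3-en-1-ylidene]methyl}amino)-3-methylbutanamide | CC1(C)CC(OCC(C)C)=CC(=O)/C1=C\N[C@H](C(C)C)C(=O)N(CC)CC
F2 | step 3 | (2R)-N,N-diethyl-2-({(E)-[(1R)-4-isobutoxy-6,6-dimethyl-2-oxo-1-(3-oxobutyl)cyclohex-3-en-1-yl]methylidene}amino)-3-methylbutanamide | O=C1C=C(OCC(C)C)CC(C)(C)[C@@]1(/C=N/[C@H](C(C)C)C(=O)N(CC)CC)CCC(C)=O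
F3 | step 10 | (2R,6R,8S)-2-bromo-8-chloro-1,1,5,9-tetramethylspiro[5.5]undeca-4,9-dien-3-one | CC1=CC(=O)[C@H](Br)C(C)(C)[C@@]12CC=C(C)[C@@H](Cl)C2
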